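**Retrosynthetic overview**

1. Kazinol K 24 ⇐ bis-silyl ether 23 (desilylation) ⇐ bis-ether 19 by one thermal double sigmatropic cascade. It closes ring C (the pyran, the only ring made) by forming the O4'–CMe2 bond last, and in the same operation moves the C5 unit on ring A from O4 to C5.
2. Enabling feature: ring C is a 2,2-dimethyl-2H-pyran fused to ring B at O4'–C4'–C5', i.e. the valence tautomer of the dienone O=C4'–C5'=CH–CH=CMe2, and C5' is the only hydrogen-bearing carbon ortho to O4' (C3' carries oxygen). On ring A the quaternary carbon of the 1,1-dimethylallyl group at C5 lies ortho to the O4 hydroxyl, the retron of an aromatic Claisen shift.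
3. 19 ⇐ diphenol 18 ⇐ chalcone 13 (conjugate reduction, then ortho-hydroxyl-assisted deoxygenation of the ketone to the propane chain) ⇐ ketone 3 + aldehyde 12 (Claisen–Schmidt union of two fragments of similar size).
4. 12 ⇐ 2-bromo-4,5-dimethoxybenzaldehyde 4 (demethylation, Stille prenylation at C6', O4'-selective tertiary propargyl ether); 3 ⇐ 2,4-dihydroxyacetophenone 1 (O4-selective prenyl ether).
5. Ring order: rings A and B are bought as benzenoid starting materials; ring C is formed in step 11.

Key step: step 11

Remark on locants: ring A = resorcinol ring (C1 carries the propane chain; O2, O4, C5); ring B = catechol-derived ring (C1' chain, O3', O4', C5', C6'); ring C = pyran ring. In the benzaldehydes 5–12, C1 (CHO) becomes C1', C2 becomes C6', O4 becomes O4' and O5 becomes O3'.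

**Route**

Step 1
Reactants: 1 2,4-dihydroxyacetophenone; 2 1-bromo-3-methylbut-2-ene (prenyl bromide)
Product: 3 1-[2-hydroxy-4-(3-methylbut-2-enyloxy)phenyl]ethanone
Conditions: K2CO3, acetone, reflux
Reagents that add atoms: 1-bromo-3-methylbut-2-ene, CC(C)=CCBr
Why: Williamson ether synthesis; the 2-hydroxyl is held in a hydrogen bond to the acetyl carbonyl, so only the more acidic and more nucleophilic 4-hydroxyl should be alkylated under mild carbonate conditions.

Step 2
Reactants: 4 2-bromo-4,5-dimethoxybenzaldehyde
Product: 5 2-bromo-4,5-dihydroxybenzaldehyde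
Conditions: BBr3, CH2Cl2, −78 °C to rt; then H2O
Reagents that add atoms: none
Why: Lewis-acid ether cleavage with BBr3 (borate complex, then SN2 attack of bromide on each methyl group) should free the catechol while the aryl bromide and the aldehyde survive.

Step 3
Reactants: 5 2-bromo-4,5-dihydroxybenzaldehyde; 6 tert-butyl(chloro)dimethylsilane
Product: 7 2-bromo-4,5-bis(tert-butyldimethylsilyloxy)benzaldehyde
Conditions: TBSCl, imidazole, DMF, rt
Reagents that add atoms: tert-butyl(chloro)dimethylsilane, CC(C)(C)[Si](C)(C)Cl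
Why: standard imidazole-promoted silylation of phenols masks the catechol so that the cross-coupling of step 4 meets no free, chelating hydroxyl groups.

Step 4
Reactants: 7 2-bromo-4,5-bis(tert-butyldimethylsilyloxy)benzaldehyde; 8 tributyl(3-methylbut-2-enyl)stannane
Product: 9 4,5-bis(tert-butyldimethylsilyloxy)-2-(3-methylbut-2-enyl)benzaldehyde
Conditions: Pd(PPh3)4 (5 mol %), toluene, 105 °C
Reagents that add atoms: tributyl(3-methylbut-2-enyl)stannane, CCCC[Sn](CCCC)(CCCC)CC=C(C)C
Why: Stille cross-coupling; oxidative addition is eased by the ortho formyl group, and reductive elimination from the η3-prenyl palladium intermediate at its unsubstituted terminus should give the linear prenyl arene.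

Step 5
Reactants: 9 4,5-bis(tert-butyldimethylsilyloxy)-2-(3-methylbut-2-enyl)benzaldehyde
Product: 10 4,5-dihydroxy-2-(3-methylbut-2-enyl)benzaldehyde
Conditions: TBAF, AcOH, THF, 0 °C
Reagents that add atoms: none
Why: fluoride-mediated desilylation driven by Si–F bond formation, buffered with acetic acid so that the catechol is not left as an air-sensitive dianion; the prenyl group has no ortho hydroxyl and should be inert.

Step 6
Reactants: 10 4,5-dihydroxy-2-(3-methylbut-2-enyl)benzaldehyde; 11 3-chloro-3-methylbut-1-yne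
Product: 12 5-hydroxy-4-(2-methylbut-3-yn-2-yloxy)-2-(3-methylbut-2-enyl)benzaldehyde
Conditions: DBU (1.05 equiv), CuCl2·2H2O (1 mol %), MeCN, 0 °C, Ar
Reagents that add atoms: 3-chloro-3-methylbut-1-yne, C#CC(C)(C)Cl
Why: copper-catalysed propargylic etherification of a phenoxide by a tertiary propargylic chloride; with about one equivalent of base only the O4 hydroxyl, para to the formyl group and clearly the more acidic one, should be ionised and etherified.

Step 7
Reactants: 3 1-[2-hydroxy-4-(3-methylbut-2-enyloxy)phenyl]ethanone; 12 5-hydroxy-4-(2-methylbut-3-yn-2-yloxy)-2-(3-methylbut-2-enyl)benzaldehyde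
Product: 13 (E)-1-[2-hydroxy-4-(3-methylbut-2-enyloxy)phenyl]-3-[5-hydroxy-4-(2-methylbut-3-yn-2-yloxy)-2-(3-methylbut-2-enyl)phenyl]prop-2-en-1-one
Conditions: KOH, EtOH/H2O, rt; then AcOH to pH 6
Reagents that add atoms: none
Why: Claisen–Schmidt condensation (aldol addition, then E1cB dehydration) should give the thermodynamically favoured (E)-enone; the tertiary propargyl ether has no propargylic hydrogen and cannot isomerise in base.

Step 8
Reactants: 13 the (E)-chalcone of step 7
Product: 14 1-[2-hydroxy-4-(3-methylbut-2-enyloxy)phenyl]-3-[5-hydroxy-4-(2-methylbut-3-yn-2-yloxy)-2-(3-methylbut-2-enyl)phenyl]propan-1-one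
Conditions: Zn dust, NH4Cl, EtOH/H2O, rt
Reagents that add atoms: none
Why: dissolving-metal conjugate reduction (electron transfer from zinc to the enone, protonation by ammonium ion) should touch only the conjugated C=C bond, since isolated trisubstituted alkenes, the terminal alkyne and the two ethers are not reducible under these conditions.

Step 9
Reactants: 14 the dihydrochalcone of step 8
Product: 18 2-{3-[5-hydroxy-4-(2-methylbut-3-yn-2-yloxy)-2-(3-methylbut-2-enyl)phenyl]propyl}-5-(3-methylbut-2-enyloxy)phenol, via bis(ethyl carbonate) 15 (not isolated), via ortho-quinone methide 16 (not isolated), via ring-B ethyl carbonate 17 (not isolated)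
Conditions: ClCO2Et, Et3N, THF, 0 °C; then NaBH4, H2O, 0 °C to rt; then NaOH, MeOH, rt
Reagents that add atoms: none
Why: ortho-hydroxyl-assisted deoxygenation of an aryl ketone: borohydride reduces the ketone of 15, the ring-A carbonate migrates to the benzylic alkoxide and is expelled by the phenoxide to give ortho-quinone methide 16, a second hydride reduces it to 17, and hydroxide then cleaves the remaining ring-B carbonate.

Step 10
Reactants: 18 the diphenol of step 9; 6 tert-butyl(chloro)dimethylsilane
Product: 19 bis(tert-butyldimethylsilyl) ether of 18 (silyl groups on O2 of ring A and on O3' of ring B)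
Conditions: TBSCl, imidazole, DMF, rt
Reagents that add atoms: tert-butyl(chloro)dimethylsilane, CC(C)(C)[Si](C)(C)Cl
Why: standard silylation of both phenols; the bulky silyloxy group at C2 of ring A is placed next to C3 on purpose to steer step 11, and the ring-B silyl ether keeps the O3' hydroxyl from adding to the neighbouring alkyne on heating.

Step 11
Reactants: 19 the bis-silyl bis-ether of step 10
Product: 23 bis(tert-butyldimethylsilyl) ether of kazinol K (silyl groups on O2 of ring A; O3' of ring B), via ortho-allenylphenol 20 (not isolated), via (Z)-ortho-quinone methide 21 (not isolated), via chromene prenyl ether 22 (not isolated)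
Conditions: PhNEt2 (degassed), 190 °C, sealed tube, Ar
Reagents that add atoms: none
Why: On ring B the aryl 1,1-dimethylpropargyl ether should undergo a [3,3] sigmatropic shift to C5' and enolise to ortho-allenylphenol 20, a 1,5-hydrogen shift from O4'–H to the central allene carbon then gives the (Z)-dienone 21, and this closes ring C by a thermal disrotatory oxa-6π electrocyclisation in which the O4'–CMe2 bond is formed, giving 22. At the same bath temperature the slower aromatic Claisen rearrangement of the ring-A prenyl ether passes through a chair-like [3,3] transition state to C5 and, after tautomerisation, leaves the 1,1-dimethylallyl group with its quaternary benzylic carbon next to the liberated O4 hydroxyl. The closest known reaction types are the thermal rearrangement of aryl 1,1-dimethylpropargyl ethers to 2,2-dimethyl-2H-chromenes and the aromatic Claisen rearrangement of aryl prenyl ethers, both classically run in hot N,N-dialkylanilines. Ring C is closed as a six-membered ring by a pericyclic 6π closure of a 1-oxatriene, which is fast because it restores the aromaticity of ring B, and the Z geometry it needs is fixed by the cyclic hydrogen shift; no stereocentre is formed. The step needs site selectivity on ring A (C5 against C3), which the bulky silyloxy group at C2 flanking C3 and the preference of a meta donor for the position para to it should secure, and on ring B, where oxygen at C3' blocks the other ortho position. The basic, degassed solvent should hold back acid-catalysed cyclisation and the abnormal Claisen isomerisation of the new ortho-(1,1-dimethylallyl)phenol, and the C6' prenyl group is a spectator.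

Step 12
Reactants: 23 the bis-silyl ether of kazinol K
Product: 24 kazinol K
Conditions: TBAF, AcOH, THF, 0 °C
Reagents that add atoms: none
Why: fluoride-mediated cleavage of the two aryl silyl ethers under buffered conditions should leave the chromene, the prenyl group and the 1,1-dimethylallyl group untouched.

**Compound list**

1 | 1-(2,4-dihydroxyphenyl)ethanone (2,4-dihydroxyacetophenone) | CC(=O)c1ccc(O)cc1O | starting material
2 | 1-bromo-3-methylbut-2-ene (prenyl bromide) | CC(C)=CCBr | starting material
3 | 1-[2-hydroxy-4-(3-methylbut-2-enyloxy)phenyl]ethanone | CC(=O)c1ccc(OCC=C(C)C)cc1O | intermediate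
4 | 2-bromo-4,5-dimethoxybenzaldehyde | COc1cc(Br)c(C=O)cc1OC | starting material
5 | 2-bromo-4,5-dihydroxybenzaldehyde | O=Cc1cc(O)c(O)cc1Br | intermediate
6 | tert-butyl(chloro)dimethylsilane | CC(C)(C)[Si](C)(C)Cl | starting material
7 | 2-bromo-4,5-bis(tert-butyldimethylsilyloxy)benzaldehyde | O=Cc1cc(O[Si](C)(C)C(C)(C)C)c(O[Si](C)(C)C(C)(C)C)cc1Br | intermediate
8 | tributyl(3-methylbut-2-enyl)stannane | CCCC[Sn](CCCC)(CCCC)CC=C(C)C | starting material
9 | 4,5-bis(tert-butyldimethylsilyloxy)-2-(3-methylbut-2-enyl)benzaldehyde | O=Cc1cc(O[Si](C)(C)C(C)(C)C)c(O[Si](C)(C)C(C)(C)C)cc1CC=C(C)C | intermediate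
10 | 4,5-dihydroxy-2-(3-methylbut-2-enyl)benzaldehyde | O=Cc1cc(O)c(O)cc1CC=C(C)C | intermediate
11 | 3-chloro-3-methylbut-1-yne | C#CC(C)(C)Cl | starting material
12 | 5-hydroxy-4-(2-methylbut-3-yn-2-yloxy)-2-(3-methylbut-2-enyl)benzaldehyde | O=Cc1cc(O)c(OC(C)(C)C#C)cc1CC=C(C)C | intermediate
13 | (E)-1-[2-hydroxy-4-(3-methylbut-2-enyloxy)phenyl]-3-[5-hydroxy-4-(2-methylbut-3-yn-2-yloxy)-2-(3-methylbut-2-enyl)phenyl]prop-2-en-1-one | CC(C)=CCOc1ccc(C(=O)/C=C/c2cc(O)c(OC(C)(C)C#C)cc2CC=C(C)C)c(O)c1 | intermediate
14 | 1-[2-hydroxy-4-(3-methylbut-2-enyloxy)phenyl]-3-[5-hydroxy-4-(2-methylbut-3-yn-2-yloxy)-2-(3-methylbut-2-enyl)phenyl]propan-1-one | CC(C)=CCOc1ccc(C(=O)CCc2cc(O)c(OC(C)(C)C#C)cc2CC=C(C)C)c(O)c1 | intermediate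
15 | bis(ethyl carbonate) of 14 (on O2 of ring A and O3' of ring B) | CCOC(=O)Oc1cc(OCC=C(C)C)ccc1C(=O)CCc1cc(OC(=O)OCC)c(OC(C)(C)C#C)cc1CC=C(C)C | intermediate
16 | (E)-ortho-quinone methide of ring A: 6-alkylidene-3-(3-methylbut-2-enyloxy)cyclohexa-2,4-dien-1-one carrying the ring-B ethyl carbonate | O=C1C=C(OCC=C(C)C)C=C/C1=C\CCc1cc(OC(=O)OCC)c(OC(C)(C)C#C)cc1CC=C(C)C | intermediate
17 | ring-B (O3') ethyl carbonate of diphenol 18 | CCOC(=O)Oc1cc(CCCc2ccc(OCC=C(C)C)cc2O)c(CC=C(C)C)cc1OC(C)(C)C#C | intermediate
18 | 2-{3-[5-hydroxy-4-(2-methylbut-3-yn-2-yloxy)-2-(3-methylbut-2-enyl)phenyl]propyl}-5-(3-methylbut-2-enyloxy)phenol | CC(C)=CCOc1ccc(CCCc2cc(O)c(OC(C)(C)C#C)cc2CC=C(C)C)c(O)c1 | intermediate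
19 | bis(tert-butyldimethylsilyl) ether of 18 | CC(C)=CCOc1ccc(CCCc2cc(O[Si](C)(C)C(C)(C)C)c(OC(C)(C)C#C)cc2CC=C(C)C)c(O[Si](C)(C)C(C)(C)C)c1 | intermediate
20 | ortho-allenylphenol: ring B with free O4'–H and a 3-methylbuta-1,2-dienyl group at C5'; ring A unchanged | CC(C)=CCOc1ccc(CCCc2cc(O[Si](C)(C)C(C)(C)C)c(O)c(C=C=C(C)C)c2CC=C(C)C)c(O[Si](C)(C)C(C)(C)C)c1 | intermediate
21 | (Z)-ortho-quinone methide of ring B: C4'=O with exocyclic C5'=CH–CH=CMe2, the dienyl arm cis to the carbonyl | O=C1C(O[Si](C)(C)C(C)(C)C)=CC(CCCc2ccc(OCC=C(C)C)cc2O[Si](C)(C)C(C)(C)C)=C(CC=C(C)C)/C1=C/C=C(C)C | intermediate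
22 | chromene prenyl ether: ring C closed, ring A still the O4 prenyl ether, both silyl ethers in place | CC(C)=CCOc1ccc(CCCc2cc(O[Si](C)(C)C(C)(C)C)c3c(c2CC=C(C)C)C=CC(C)(C)O3)c(O[Si](C)(C)C(C)(C)C)c1 | intermediate
23 | bis(tert-butyldimethylsilyl) ether of kazinol K (O2 of ring A, O3' of ring B) | C=CC(C)(C)c1cc(CCCc2cc(O[Si](C)(C)C(C)(C)C)c3c(c2CC=C(C)C)C=CC(C)(C)O3)c(O[Si](C)(C)C(C)(C)C)cc1O | intermediate
24 | kazinol K | C=CC(C)(C)c1cc(CCCc2cc(O)c3c(c2CC=C(C)C)C=CC(C)(C)O3)c(O)cc1O | target

**Step count and risks**

Total step count: 12. Longest linear sequence: 11 steps (4 to 24, steps 2 to 12); ketone 3 joins in step 7 after one step.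

Steps most likely to fail:

Step 11. Process: the ring-A shift is slower than the ring-B cascade, so during the longer heating the new ortho-(1,1-dimethylallyl)phenol may isomerise by the abnormal Claisen (ene/retro-ene) pathway or lose its C5 unit, and some migration to C3 may occur. The fallback sets out from 19 and comes back at 24; it replaces the single unassisted cascade by two thermal stages with in-flask acylation. 19 is heated in DMF at 130 °C, where only the ring-B propargyl ether should react, and chromene prenyl ether 22 is isolated. 22 is then heated in PhNEt2 with Ac2O and NaOAc at 185 °C, so that the phenol released by the ring-A Claisen shift is acetylated at once and cannot react further, giving the O4 acetate of 23 F1. K2CO3 in MeOH then cleaves the acetate and both aryl silyl ethers and should give 24 directly.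

Step 6. Process: loss of site selectivity between O4 and O5 (etherification at O5 or at both oxygens), or copper-promoted oxidation of the free catechol. The fallback sets out from 9 and comes back at 12; it replaces acidity control by protecting-group control. The silyl ether para to the formyl group of 9 is the more labile one and should be cleaved alone with Cs2CO3 in DMF/H2O at 0 °C, giving 5-(tert-butyldimethylsilyloxy)-4-hydroxy-2-(3-methylbut-2-enyl)benzaldehyde F2. Its single free phenol is etherified with 11 (DBU, CuCl2·2H2O, MeCN, 0 °C) to 5-(tert-butyldimethylsilyloxy)-4-(2-methylbut-3-yn-2-yloxy)-2-(3-methylbut-2-enyl)benzaldehyde F3. TBAF/AcOH then gives 12.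

Step 8. Process: reductive dimerisation of the enone radical anion, over-reduction to the alcohol, or cyclisation of the 2'-hydroxychalcone to the flavanone in place of clean 1,4-reduction. The fallback sets out from 12 (with 3) and comes back at 14; it makes the C2–C3 bond of the chain by enolate alkylation, so that no enone is formed at all. 12 is silylated (TIPSCl, imidazole, DMF) to 4-(2-methylbut-3-yn-2-yloxy)-2-(3-methylbut-2-enyl)-5-(triisopropylsilyloxy)benzaldehyde F4 and reduced with NaBH4 in MeOH to the benzylic alcohol F5. Appel bromination (CBr4, PPh3, CH2Cl2, 0 °C) gives the benzylic bromide F6, which is used at once to alkylate the dianion of ketone 3 (LDA, 2.2 equiv, THF, −78 °C) on carbon, giving the ring-B silyl ether of 14 F7. TBAF/AcOH then gives 14.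

**Further compounds**

F1 | step 11 | O4 acetate of 23 (bis-silyl kazinol K acetate) | C=CC(C)(C)c1cc(CCCc2cc(O[Si](C)(C)C(C)(C)C)c3c(c2CC=C(C)C)C=CC(C)(C)O3)c(O[Si](C)(C)C(C)(C)C)cc1OC(C)=O
F2 | step 6 | 5-(tert-butyldimethylsilyloxy)-4-hydroxy-2-(3-methylbut-2-enyl)benzaldehyde | O=Cc1cc(O[Si](C)(C)C(C)(C)C)c(O)cc1CC=C(C)C
F3 | step 6 | 5-(tert-butyldimethylsilyloxy)-4-(2-methylbut-3-yn-2-yloxy)-2-(3-methylbut-2-enyl)benzaldehyde | O=Cc1cc(O[Si](C)(C)C(C)(C)C)c(OC(C)(C)C#C)cc1CC=C(C)C
F4 | step 8 | 4-(2-methylbut-3-yn-2-yloxy)-2-(3-methylbut-2-enyl)-5-(triisopropylsilyloxy)benzaldehyde | O=Cc1cc(O[Si](C(C)C)(C(C)C)C(C)C)c(OC(C)(C)C#C)cc1CC=C(C)C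
F5 | step 8 | [4-(2-methylbut-3-yn-2-yloxy)-2-(3-methylbut-2-enyl)-5-(triisopropylsilyloxy)phenyl]methanol | OCc1cc(O[Si](C(C)C)(C(C)C)C(C)C)c(OC(C)(C)C#C)cc1CC=C(C)C
F6 | step 8 | 1-(bromomethyl)-4-(2-methylbut-3-yn-2-yloxy)-2-(3-methylbut-2-enyl)-5-(triisopropylsilyloxy)benzene | BrCc1cc(O[Si](C(C)C)(C(C)C)C(C)C)c(OC(C)(C)C#C)cc1CC=C(C)C
F7 | step 8 | ring-B triisopropylsilyl ether of dihydrochalcone 14 | CC(C)=CCOc1ccc(C(=O)CCc2cc(O[Si](C(C)C)(C(C)C)C(C)C)c(OC(C)(C)C#C)cc2CC=C(C)C)c(O)c1
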